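The earlier runs and the new flask are calculated for substances that don't exist; the scatter is artificial.

The first count to make is how many times the gas in solution has to be replaced, and the rate constants can wait.

| flask | substrate | gas | temperature | remark | time |
|---|---|---|---|---|---|
| Monday's | 0.025 M | 1.8 mM (held) | −15 °C | run made earlier |  |
| Friday's | 0.038 M | 1.8 mM (held) | 20 °C | run made earlier |  |
| grey | 0.050 M | 1.8 mM (held) | 50 °C |  | 40 h |
| green | 0.050 M | 1.8 mM (held) | 20 °C |  | 40 h |
| violet | 0.050 M | 1.8 mM (held) | −10 °C |  | 40 h |

| run | time / h | target / % | over-reaction product / % |
|---|---|---|---|
| Monday's | 96.0 | 0 | 0.2 |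
| Monday's | 192 | 0.7 | 0 |
| Monday's | 288 | 0.3 | 0 |
| Monday's | 360 | 0 | 0 |
| Monday's | 480 | 0.3 | 0 |
| Monday's | 600 | 0 | 0 |
| Friday's | 20.0 | 1.2 | 1.1 |
| Friday's | 40.0 | 4.5 | 0.7 |
| Friday's | 48.0 | 7.0 | 0.1 |
| Friday's | 72.0 | 11.2 | 2.4 |
| Friday's | 96.0 | 15.0 | 5.5 |
| Friday's | 120 | 20.2 | 10.6 |

(scatter of a reading: 1 percentage point)

- at the start none of the gas is in solution

* the flask that comes out highest in share of target in all that became target or over-reaction product, or "all alike" when all lie within 1.5 percentage points (grey / green / violet / all alike)
* share of target in all that became target or over-reaction product, grey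
* share of target in all that became target or over-reaction product, green
* share of target in all that became target or over-reaction product, violet

A saturated solution holds gas for 3.60% of the charge in grey, green and violet. If each substrate takes up one gas, converting the whole charge costs 27.8 refills, the number of times the dissolved gas must be replaced. A pseudo-first-order treatment, with the rate constant multiplied by a steady gas level, holds for as long as dissolving keeps pace with that demand.

Friday's run gives a reading of the pace at 20 °C, as far as its products show it. Target and over-reaction product together read 30.8% of its charge at 120 h, which, reckoned on that charge, averages 0.0542 h⁻¹ in refills. To take up its charge within 40 h, grey needs 0.694 h⁻¹, which is 12.8 times Friday's reading. At the start none of the gas is in solution, so it has to dissolve first.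

Because grey's need lies far above that reading, this reckoning expects grey's uptake to be held back by dissolving and, if over-reaction costs gas too, target to be lost more slowly than at a steady gas level. Monday's run at −15 °C reads no more than 0.7% of target, so violet should convert little and keep a high share. The order expected is violet, green, grey, with no figure committed for grey.

The forecast names violet. It gives 10% for grey (0% to 35%), expecting that “little target survives”, then 87% for green (78% to 93%) and 98% for violet (92% to 100%). This reckoning differs from the forecast on grey, placing the share above the forecast's figure.

The flask violet comes highest at 99.4%, green gives 90.7%, and both lie inside the forecast's ranges. Grey gives 70.9%, which is 61 percentage points above the forecast. In grey at 40.0 h, the coupling partner, which is the dissolved gas, stands at 0.481% of the charge against a full 3.60%, and 28.0% of the substrate remains. Counting one gas for each substrate taken up and one for each over-reaction, grey has used 25.6 refills, on average 0.639 h⁻¹.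

    intermediate → target (k = 0.00546 h⁻¹, Ea = 112 kJ mol⁻¹)
    substrate + coupling partner → intermediate (k = 12.8 L mol⁻¹ h⁻¹, Ea = 69.0 kJ mol⁻¹)
    coupling partner + target → over-reaction product (k = 6.58 L mol⁻¹ h⁻¹, Ea = 68.0 kJ mol⁻¹)
    gas ⇌ coupling partner, rate k4*(csat - [coupling partner]) (kL = 0.714 h⁻¹)
    (constants at 20 °C)

Green read at 4.0 d has used 22.7 refills, on average 0.236 h⁻¹, which is slower than grey's average. Scaling grey's shortfall by that pace puts the coupling partner at 2.45% of the charge, and the computed value is 2.81%.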